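## Structural features

The target is a chamigrene-type spiro[5.5]undecadiene, labelled here C1–C11 (labels used in all names below): ring A is C1(CH3)=C2H–C3H(OH)–C4H(Br)–C5(CH3)2–C6, ring B is C6–C7H2–C8H2–C9(CH3)=C10(Br)–C11H2, and C6 is the spiro atom. C6 is an all-carbon quaternary stereocenter bonded directly to the quaternary C5, so the C5–C6 region is the most congested part of the molecule. C6 is stereogenic only because the two ring B arms differ at the remote C9/C10 positions, so its configuration is hard to impose by a reagent acting at C6 and gives only a weak bias when C3 and C4 are set afterwards. C3 (S, OH) and C4 (S, Br) are contiguous and trans (both equatorial), with bromine on the ring A face that carries C11 and hydroxyl on the face that carries C7. Fragile groups are the secondary bromide beside a free alcohol (epoxide closure under base), the allylic alcohol (ionisation) and the tetrasubstituted alkenyl bromide C9=C10, which does not tolerate zerovalent palladium or nickel, alkyllithiums or dissolving metals once formed. The key step exploits the allylic triad C2–C1=C6 of ring A: C6 is the terminus of an allyl unit whose other end, C2, is a plain sp2 CH in the target, so an oxygen placed temporarily on C2 can hand a carbon substituent to C6 by a suprafacial [3,3] shift and transfer its configuration to the spiro atom. C1–C6, their three methyl groups and the C3 oxygen are also the skeleton of commercial 2,6,6-trimethylcyclohex-2-ene-1,4-dione (1), whose hindered carbonyl carbon is C6, so the real difficulty (quaternary C6 beside C5, its configuration, and the bromoalkene) is met by turning that carbonyl carbon into the spiro centre.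

## Logic of the disconnections

20 ⇒ 19. Cut: C3–H. The trans-diequatorial bromohydrin is the more stable C3 epimer, so the last step is a reversible hydride transfer to the C3 carbonyl of 19. Gain: one stereocenter less. Demand: conditions that equilibrate C3 without touching either C–Br bond or the C4 configuration.

19 ⇒ 17. Cut: C4–Br. The bromine is placed by electrophilic bromination of the kinetic C3/C4 enolate of 17. Gain: ring A becomes an achiral enone unit and C6 is the only stereocenter left. Demand: facial selection at C4 from the C6 environment alone.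

17 ⇒ 16 ⇒ 15. Cuts: the C3 carbonyl is masked as a ketal (16) and C10–Br is traced to C10–O (15). Gain: the tetrasubstituted bromoalkene is reduced to carbonyl chemistry. Demand: a halogen exchange that keeps the C9=C10 position and tolerates the ketal.

15 ⇒ 13. Cuts: O–S and C8–H. The enol triflate comes from conjugate reduction of the C8=C9 enone of 13 and O-trapping of the resulting enolate. Gain: the position of the ring B double bond is fixed by the enone, not by a selective enolisation. Demand: 1,4-hydride delivery to a β-monosubstituted, α-methyl enone.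

13 ⇒ 12. Cut: C8=C9 (ring-closing metathesis). Ring B is closed away from C6 and away from the future halogen. Gain: ring B becomes two acyclic arms on C6. Demand: metathesis between a neopentylic allyl group and an isopropenyl ketone.

12 ⇒ 9 + 10. Cut: C9–C10 (acyl substitution of an amide by the organolithium 11 made from 10). Gain: the C11–C10 arm is reduced to an acetamide unit. Demand: mono-addition to the hindered amide.

9 ⇒ 6 + 7 (key). Cut: C6–C11, with the C6 configuration. The bond is made by a [3,3] shift of 8, the ketene N,O-acetal of the C2 carbinol. In one sentence: the spiro stereocenter and its second carbon arm arise together by 1,3-chirality transfer in the amide-acetal Claisen rearrangement of 6. Gain: the quaternary stereocenter beside C5 is replaced by a secondary carbinol in a monocyclic compound. Demand: enantiopure 6, and a sigmatropic shift that prevails over the congestion at C5/C6.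

6 ⇒ 5. Cut: C2–H (enantioselective carbonyl reduction). Gain: the only externally controlled stereocenter is a secondary alcohol. Demand: differentiation of the two fully substituted flanks of the C2 carbonyl.

5 ⇒ 4 ⇒ 2 + 3. Cuts: the C2 oxygen is traced to C6 by a 1,3-oxidative transposition, and C6–C7 to allyl addition of 3 to the C6 carbonyl of 2. Gain: both arms on C6 are introduced at a carbonyl carbon. Demand: 1,2-addition to a hindered enone carbonyl.

2 ⇒ 1. Cut: the two ketal C–O bonds at C3. The less hindered carbonyl of 1 is masked selectively. Gain: a commercial starting material holding all nine carbons of ring A.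

## Other disconnections considered

Alternative 1: Cut C6–C11 and C7–C8, closing ring B in one step. The forward key step is a catalytic enantioselective Diels–Alder reaction of 3-ethoxy-5,5-dimethyl-6-methylidenecyclohex-2-en-1-one A1 with 2-bromo-3-methylbuta-1,3-diene A2 to the spiro vinylogous ester A3. This is the first plan that comes to mind. The C9/C10 pattern would depend on which of two weak 2-substituents of A2 (methyl or bromine) directs the orientation, and no mechanistic reason favours one strongly. Facial control would have to come from a chiral Lewis acid on a cross-conjugated dienophile whose reacting carbon becomes quaternary beside C5. A2 is also a labile diene. The chosen plan sets C6 through a cyclic transition state from an sp3 carbinol and builds the bromoalkene regiospecifically from a carbonyl.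

Alternative 2: Cut C6–C11, then C9=C10. The forward key steps are an enantioselective palladium-catalysed α′-allylation of a 3-alkoxy-5,5-dimethylcyclohexenone enolate to the quaternary ketone A4, then ring-closing metathesis to A3. Zerovalent palladium would be expected to insert into the alkenyl C–Br bond of the 2-bromoallyl arm in competition with the allylation. The metathesis would have to pass through an α-bromo ruthenium alkylidene and form a tetrasubstituted alkene. Carrying chlorine or a placeholder instead costs steps. The chosen plan closes ring B at C8=C9 as a trisubstituted enone and introduces bromine afterwards from oxygen.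

Alternative 3: Cut C5–C6 (biomimetic). The forward key step is a bromonium-initiated cation–olefin cyclisation of (E)-1-bromo-2-methyl-4-(6-methylhept-5-en-2-ylidene)cyclohex-1-ene A5 to the dibromodiene A6, followed by allylic oxidation at C3. The C4/C6 relationship would be dictated by the geometry of the tetrasubstituted exocyclic alkene of A5. Its two ring arms differ only at remote C9/C10, so no olefination can be expected to set that geometry. Absolute control would need an enantioselective bromonium transfer in the presence of two other alkenes. Termination by proton loss can give endo and exo alkenes. The C3 oxygen would require a late C–H oxidation with several competing allylic sites. The chosen plan carries the C3 oxygen from the start and does not depend on alkene geometry.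

Key step: step 5

## Steps

Step 1
Reactants: 1 2,6,6-trimethylcyclohex-2-ene-1,4-dione (ketoisophorone)
Product: 2 7,9,9-trimethyl-1,4-dioxaspiro[4.5]dec-6-en-8-one
Conditions: HOCH2CH2OH, TsOH (cat.), PhMe, reflux, Dean–Stark
Reagents that add atoms: ethane-1,2-diol, OCCO
Why: Acid-catalysed ketalisation; the C3 carbonyl (between CH= and CH2) reacts, while the C6 carbonyl between C5(CH3)2 and C1(CH3)= is too hindered, so the mono-ketal should form; no stereocenter.

Step 2
Reactants: 2 7,9,9-trimethyl-1,4-dioxaspiro[4.5]dec-6-en-8-one; 3 allylmagnesium bromide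
Product: 4 7,9,9-trimethyl-8-(prop-2-enyl)-1,4-dioxaspiro[4.5]dec-6-en-8-ol (racemic)
Conditions: allylMgBr, THF, −78 → 0 °C; then H2O
Reagents that add atoms: allylmagnesium bromide 3, C=CC[Mg]Br
Why: Grignard 1,2-addition; allylmagnesium halides add to hindered enone carbonyls through a six-membered allyl-transfer transition state and do not add 1,4; the new carbinol centre is racemic and is erased in step 3.

Step 3
Reactants: 4 7,9,9-trimethyl-8-(prop-2-enyl)-1,4-dioxaspiro[4.5]dec-6-en-8-ol
Product: 5 7,9,9-trimethyl-8-(prop-2-enyl)-1,4-dioxaspiro[4.5]dec-7-en-6-one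
Conditions: (C5H5NH)[CrO3Cl], NaOAc, 4 Å MS, CH2Cl2, 25 °C
Reagents that add atoms: pyridinium chlorochromate, [O-][Cr](=O)(=O)Cl.c1cc[nH+]cc1
Why: Babler–Dauben oxidative transposition: the chromate ester of the tertiary allylic alcohol undergoes a [3,3] shift that moves oxygen from C6 to C2 and is then oxidised to the enone, which makes C6 the sp2 allyl terminus needed in step 5; acetate buffers the acid so that the ketal survives.

Step 4
Reactants: 5 7,9,9-trimethyl-8-(prop-2-enyl)-1,4-dioxaspiro[4.5]dec-7-en-6-one
Product: 6 (6R)-7,9,9-trimethyl-8-(prop-2-enyl)-1,4-dioxaspiro[4.5]dec-7-en-6-ol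
Conditions: (R)-2-methyl-CBS-oxazaborolidine (20 mol %), catecholborane, PhMe, −78 °C; then H2O
Reagents that add atoms: none
Why: Corey–Bakshi–Shibata reduction, well precedented for 2-methylcyclohex-2-enones: the ring boron is expected to bind the carbonyl lone pair on the C3 side because the in-plane C1 methyl blocks the other, so the (R)-catalyst should deliver hydride to the face that gives (R)-C2; catecholborane at −78 °C leaves the terminal alkene alone.

Step 5
Reactants: 6 (6R)-7,9,9-trimethyl-8-(prop-2-enyl)-1,4-dioxaspiro[4.5]dec-7-en-6-ol; 7 1,1-dimethoxy-N,N-dimethylethanamine (N,N-dimethylacetamide dimethyl acetal)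
Product: 9 2-[(8R)-7,9,9-trimethyl-8-(prop-2-enyl)-1,4-dioxaspiro[4.5]dec-6-en-8-yl]-N,N-dimethylacetamide, via ketene N,O-acetal 8 (not isolated)
Conditions: MeC(OMe)2NMe2, xylenes, 140 °C
Reagents that add atoms: N,N-dimethylacetamide dimethyl acetal 7, COC(C)(OC)N(C)C
Why: Eschenmoser–Claisen rearrangement: 6 exchanges one methoxy group of 7, loss of a second methanol gives the ketene N,O-acetal 8, and its O–C2–C1=C6 allyl unit and the ketene C=C pass through a six-membered cyclic transition state that breaks C2–O and forms C6–C11. The closest known reaction type is the amide-acetal Claisen rearrangement of 3-substituted cyclohex-2-enols that creates quaternary ring carbons. No ring is closed in this step; ring B is completed in step 7 from the two arms now held on C6. The only new stereocenter is C6 and it is fixed by the ring: the migrating two-carbon unit can reach C6 only on the face of ring A that carried the C2–O bond (suprafacial 1,3-chirality transfer), so (R)-C2 becomes (R)-C6 with C11 on the face of the future C4–Br bond and C7 on the other, while C2 becomes the sp2 CH of the target. Regiochemistry is unambiguous because the allyl system has a single terminus, and elimination cannot compete because neither C1 (sp2) nor C3 (fully substituted ketal carbon) carries a hydrogen β to the oxygen. The step needs the shift to overcome the congestion of a new quaternary carbon beside C5(CH3)2; the gain of an amide carbonyl and the intramolecular, neutral conditions (which also spare the ketal) should secure this, and the temperature is kept below that of a Cope shift of the resulting 1,5-diene.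

Step 6
Reactants: 9 2-[(8R)-7,9,9-trimethyl-8-(prop-2-enyl)-1,4-dioxaspiro[4.5]dec-6-en-8-yl]-N,N-dimethylacetamide; 10 2-bromopropene
Product: 12 3-methyl-1-[(8R)-7,9,9-trimethyl-8-(prop-2-enyl)-1,4-dioxaspiro[4.5]dec-6-en-8-yl]but-3-en-2-one, via isopropenyllithium 11 (not isolated)
Conditions: 10, Li, Et2O, 0 °C; then 9, THF, −78 → 0 °C; then H2O
Reagents that add atoms: 2-bromopropene 10, CC(Br)=C
Why: Addition of an alkenyllithium to an N,N-dimethylamide: the tetrahedral lithium hemiaminal is stable until hydrolysis, so the ketone is released only on work-up and is not attacked twice; C6 is not touched.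

Step 7
Reactants: 12 3-methyl-1-[(8R)-7,9,9-trimethyl-8-(prop-2-enyl)-1,4-dioxaspiro[4.5]dec-6-en-8-yl]but-3-en-2-one
Product: 13 (6R)-1,5,5,9-tetramethylspiro[5.5]undeca-1,8-diene-3,10-dione 3-(ethane-1,2-diyl ketal)
Conditions: second-generation Grubbs catalyst RuCl2(=CHPh)(H2IMes)(PCy3) (5 mol %), CH2Cl2, 40 °C
Reagents that add atoms: none
Why: Ring-closing metathesis between the allyl CH=CH2 and the isopropenyl ketone closes ring B as a six-membered 2-methyl enone (trisubstituted C8=C9) with loss of ethene; the trisubstituted ring A alkene beside C6 and the ketal are inert, and the closure is two atoms away from the future halogen site.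

Step 8
Reactants: 13 (6R)-1,5,5,9-tetramethylspiro[5.5]undeca-1,8-diene-3,10-dione 3-(ethane-1,2-diyl ketal)
Product: 15 (6R)-3,3-(ethane-1,2-diyldioxy)-1,5,5,9-tetramethylspiro[5.5]undeca-1,9-dien-10-yl trifluoromethanesulfonate, via lithium enolate 14 (not isolated)
Conditions: LiBH(s-Bu)3, THF, −78 °C; then PhNTf2, −78 → 0 °C; then H2O
Reagents that add atoms: N-phenylbis(trifluoromethanesulfonimide), O=S(=O)(N(c1ccccc1)S(=O)(=O)C(F)(F)F)C(F)(F)F
Why: Conjugate reduction by the hindered borohydride gives the C9=C10 enolate 14 regiospecifically (as with carvone-type 2-methyl enones), and O-sulfonylation fixes the tetrasubstituted double bond where the target has it, with oxygen on the future C–Br carbon.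

Step 9
Reactants: 15 (6R)-3,3-(ethane-1,2-diyldioxy)-1,5,5,9-tetramethylspiro[5.5]undeca-1,9-dien-10-yl trifluoromethanesulfonate
Product: 16 (6R)-10-bromo-1,5,5,9-tetramethylspiro[5.5]undeca-1,9-dien-3-one ethane-1,2-diyl ketal
Conditions: Ni(cod)2 (10 mol %), LiBr, DMA/THF, 25 °C
Reagents that add atoms: lithium bromide, [Li+].[Br-]
Why: Halogen exchange of an enol triflate under zerovalent nickel catalysis (oxidative addition into C10–O, triflate/bromide exchange on nickel, C10–Br reductive elimination); oxygen is replaced by bromine with the double bond held in place, and the ketal and the isolated alkene are tolerated.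

Step 10
Reactants: 16 (6R)-10-bromo-1,5,5,9-tetramethylspiro[5.5]undeca-1,9-dien-3-one ethane-1,2-diyl ketal
Product: 17 (6R)-10-bromo-1,5,5,9-tetramethylspiro[5.5]undeca-1,9-dien-3-one
Conditions: 1 M HCl, THF, 25 °C
Reagents that add atoms: water, O
Why: Acid hydrolysis of the allylic ketal returns the C3 carbonyl in conjugation with C1=C2; the alkenyl bromide and the quaternary centre are inert to dilute acid.

Step 11
Reactants: 17 (6R)-10-bromo-1,5,5,9-tetramethylspiro[5.5]undeca-1,9-dien-3-one
Product: 19 (4S,6S)-4,10-dibromo-1,5,5,9-tetramethylspiro[5.5]undeca-1,9-dien-3-one, via lithium dienolate 18 (not isolated)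
Conditions: LiN(i-Pr)2, THF, −78 °C; then NBS, −78 °C; then H2O
Reagents that add atoms: N-bromosuccinimide, O=C1CCC(=O)N1Br
Why: Kinetic α′-deprotonation at C4 (as with isophorone) gives the cross-conjugated dienolate 18, which is brominated at C4; bromine should enter anti to the pseudo-axial C5 methyl and therefore syn to the pseudo-axial ring B methylene on C6, and the half-chair with the allylic C11 (not C7) pseudo-axial is the one expected to react, which puts Br on the C11 face (4S); the C6 descriptor changes from R to S only because C5 now outranks C1.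

Step 12
Reactants: 19 (4S,6S)-4,10-dibromo-1,5,5,9-tetramethylspiro[5.5]undeca-1,9-dien-3-one
Product: 20 (3S,4S,6S)-4,10-dibromo-1,5,5,9-tetramethylspiro[5.5]undeca-1,9-dien-3-ol (target)
Conditions: Al(O-i-Pr)3, i-PrOH, PhMe, 80 °C (acetone not distilled off)
Reagents that add atoms: none
Why: Meerwein–Ponndorf–Verley reduction: hydride is transferred reversibly from isopropoxide within a six-membered aluminium chelate, so with acetone kept in the flask the C3 epimers equilibrate through 19; the alcohol with OH pseudo-equatorial and trans to the equatorial C4–Br should accumulate, because the cis epimer would hold OH 1,3-diaxial to the axial C5 methyl; the C–Br bonds are not touched, as in the classical reduction of α-bromo ketones.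

## Compound list

1 | 2,6,6-trimethylcyclohex-2-ene-1,4-dione (ketoisophorone) | CC1=CC(=O)CC(C)(C)C1=O | starting material
2 | 7,9,9-trimethyl-1,4-dioxaspiro[4.5]dec-6-en-8-one | CC1=CC2(OCCO2)CC(C)(C)C1=O | intermediate
3 | allylmagnesium bromide | C=CC[Mg]Br | starting material
4 | 7,9,9-trimethyl-8-(prop-2-enyl)-1,4-dioxaspiro[4.5]dec-6-en-8-ol (racemic) | CC1=CC2(OCCO2)CC(C)(C)C1(O)CC=C | intermediate
5 | 7,9,9-trimethyl-8-(prop-2-enyl)-1,4-dioxaspiro[4.5]dec-7-en-6-one | C=CCC1=C(C)C(=O)C2(OCCO2)CC1(C)C | intermediate
6 | (6R)-7,9,9-trimethyl-8-(prop-2-enyl)-1,4-dioxaspiro[4.5]dec-7-en-6-ol | C=CCC1=C(C)[C@@H](O)C2(OCCO2)CC1(C)C | intermediate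
7 | 1,1-dimethoxy-N,N-dimethylethanamine (N,N-dimethylacetamide dimethyl acetal) | COC(C)(OC)N(C)C | starting material
8 | (6R)-6-{[1-(dimethylamino)ethenyl]oxy}-7,9,9-trimethyl-8-(prop-2-enyl)-1,4-dioxaspiro[4.5]dec-7-ene (ketene N,O-acetal) | C=CCC1=C(C)[C@@H](OC(=C)N(C)C)C2(OCCO2)CC1(C)C | intermediate
9 | 2-[(8R)-7,9,9-trimethyl-8-(prop-2-enyl)-1,4-dioxaspiro[4.5]dec-6-en-8-yl]-N,N-dimethylacetamide | CC1=CC2(OCCO2)CC(C)(C)[C@@]1(CC=C)CC(=O)N(C)C | intermediate
10 | 2-bromopropene | CC(Br)=C | starting material
11 | isopropenyllithium | [Li]C(C)=C | intermediate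
12 | 3-methyl-1-[(8R)-7,9,9-trimethyl-8-(prop-2-enyl)-1,4-dioxaspiro[4.5]dec-6-en-8-yl]but-3-en-2-one | CC1=CC2(OCCO2)CC(C)(C)[C@@]1(CC=C)CC(=O)C(C)=C | intermediate
13 | (6R)-1,5,5,9-tetramethylspiro[5.5]undeca-1,8-diene-3,10-dione 3-(ethane-1,2-diyl ketal) | CC1=CC2(OCCO2)CC(C)(C)[C@]13CC=C(C)C(=O)C3 | intermediate
14 | lithium C9=C10 enolate of the C10 ketone, ring A as in 13 | CC1=CC2(OCCO2)CC(C)(C)[C@]13CCC(C)=C(O[Li])C3 | intermediate
15 | (6R)-3,3-(ethane-1,2-diyldioxy)-1,5,5,9-tetramethylspiro[5.5]undeca-1,9-dien-10-yl trifluoromethanesulfonate | CC1=CC2(OCCO2)CC(C)(C)[C@]13CCC(C)=C(OS(=O)(=O)C(F)(F)F)C3 | intermediate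
16 | (6R)-10-bromo-1,5,5,9-tetramethylspiro[5.5]undeca-1,9-dien-3-one ethane-1,2-diyl ketal | CC1=CC2(OCCO2)CC(C)(C)[C@]13CCC(C)=C(Br)C3 | intermediate
17 | (6R)-10-bromo-1,5,5,9-tetramethylspiro[5.5]undeca-1,9-dien-3-one | CC1=CC(=O)CC(C)(C)[C@]12CCC(C)=C(Br)C2 | intermediate
18 | lithium C3=C4 dienolate of 17 | CC1=CC(O[Li])=CC(C)(C)[C@]12CCC(C)=C(Br)C2 | intermediate
19 | (4S,6S)-4,10-dibromo-1,5,5,9-tetramethylspiro[5.5]undeca-1,9-dien-3-one | CC1=CC(=O)[C@@H](Br)C(C)(C)[C@]12CCC(C)=C(Br)C2 | intermediate
20 | (3S,4S,6S)-4,10-dibromo-1,5,5,9-tetramethylspiro[5.5]undeca-1,9-dien-3-ol | CC1=C[C@H](O)[C@@H](Br)C(C)(C)[C@]12CCC(C)=C(Br)C2 | target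

## Step count and least certain steps

Total step count: 12. Longest linear sequence: 12 steps from 1.

Step 5 (key step). What may go wrong: the sigmatropic shift may be slow because it creates a quaternary carbon beside C5(CH3)2, so the acetal exchange reverts; prolonged heating may also induce a Cope shift of the allyl group from C6 to C2 in the 1,5-diene product. Fallback, from 6, returning at 12: acetylation of 6 (Ac2O, DMAP) gives the acetate F1. Ireland–Claisen rearrangement of its silyl ketene acetal (LiN(i-Pr)2, Me3SiCl, THF, −78 → 25 °C, acidic work-up) gives the carboxylic acid F2 at or below room temperature with the same suprafacial transfer. Excess isopropenyllithium converts F2 directly into 12.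

Step 11. What may go wrong: poor facial selectivity in the bromine transfer, because the two faces of dienolate 18 differ only in which ring B methylene (C7 or C11) lies over them. Fallback, from 17, returning at 19: the bromination is run without relying on selectivity and the C4 epimer F3 is separated from 19 by chromatography. F3 is returned to 17 by reductive debromination with zinc in acetic acid and brominated again.

Step 12. What may go wrong: incomplete equilibration that leaves the kinetic cis alcohol; enolisation of 19 under the aluminium alkoxide with loss of C4 configuration before reduction; or epoxide closure of the product alkoxide. Fallback, from 19, returning at 20: kinetic hydride delivery to the open face with i-Bu2AlH at −78 °C gives the cis bromohydrin F4. Mitsunobu inversion at C3 (PPh3, diisopropyl azodicarboxylate, 4-nitrobenzoic acid) gives the 4-nitrobenzoate F5. Methanolysis (K2CO3, MeOH, 0 °C) releases 20.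

Step 4. What may go wrong: low enantioselectivity, because both flanks of the C2 carbonyl are fully substituted carbons and the catalyst may not differentiate them; hydroboration of the allyl group is a lesser risk. Fallback, from 5, returning at 6: Luche reduction (NaBH4, CeCl3, MeOH) gives the racemic alcohol F6. F6 is resolved by preparative chromatography on a chiral stationary phase to give 6. The unwanted (6S)-alcohol F7 is returned to 5 by oxidation with Dess–Martin periodinane.

Step 9. What may go wrong: slow oxidative addition into the tetrasubstituted enol triflate, or protonation or homocoupling of the alkenylnickel intermediate. Fallback, from 15, returning at 16: stannylation with Me3SnSnMe3, Pd(PPh3)4 and LiCl in dioxane gives the alkenylstannane F8. Ipso-bromodestannylation of F8 with NBS in MeCN at 0 °C gives 16.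

## Further compounds

F1 | step 5 | (6R)-7,9,9-trimethyl-8-(prop-2-enyl)-1,4-dioxaspiro[4.5]dec-7-en-6-yl acetate | C=CCC1=C(C)[C@@H](OC(C)=O)C2(OCCO2)CC1(C)C
F2 | step 5 | 2-[(8R)-7,9,9-trimethyl-8-(prop-2-enyl)-1,4-dioxaspiro[4.5]dec-6-en-8-yl]acetic acid | CC1=CC2(OCCO2)CC(C)(C)[C@@]1(CC=C)CC(=O)O
F3 | step 11 | (4R,6S)-4,10-dibromo-1,5,5,9-tetramethylspiro[5.5]undeca-1,9-dien-3-one | CC1=CC(=O)[C@H](Br)C(C)(C)[C@]12CCC(C)=C(Br)C2
F4 | step 12 | (3R,4S,6S)-4,10-dibromo-1,5,5,9-tetramethylspiro[5.5]undeca-1,9-dien-3-ol | CC1=C[C@@H](O)[C@@H](Br)C(C)(C)[C@]12CCC(C)=C(Br)C2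
F5 | step 12 | (3S,4S,6S)-4,10-dibromo-1,5,5,9-tetramethylspiro[5.5]undeca-1,9-dien-3-yl 4-nitrobenzoate | CC1=C[C@H](OC(=O)c3ccc(cc3)[N+](=O)[O-])[C@@H](Br)C(C)(C)[C@]12CCC(C)=C(Br)C2
F6 | step 4 | racemic 7,9,9-trimethyl-8-(prop-2-enyl)-1,4-dioxaspiro[4.5]dec-7-en-6-ol | C=CCC1=C(C)C(O)C2(OCCO2)CC1(C)C
F7 | step 4 | (6S)-7,9,9-trimethyl-8-(prop-2-enyl)-1,4-dioxaspiro[4.5]dec-7-en-6-ol | C=CCC1=C(C)[C@H](O)C2(OCCO2)CC1(C)C
F8 | step 9 | (6R)-1,5,5,9-tetramethyl-10-(trimethylstannyl)spiro[5.5]undeca-1,9-dien-3-one ethane-1,2-diyl ketal | CC1=CC2(OCCO2)CC(C)(C)[C@]13CCC(C)=C([Sn](C)(C)C)C3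
A1 | alternative 1 | 3-ethoxy-5,5-dimethyl-6-methylidenecyclohex-2-en-1-one | CCOC1=CC(=O)C(=C)C(C)(C)C1
A2 | alternative 1 | 2-bromo-3-methylbuta-1,3-diene | C=C(C)C(Br)=C
A3 | alternative 1 | (6R)-10-bromo-3-ethoxy-5,5,9-trimethylspiro[5.5]undeca-2,9-dien-1-one | CCOC1=CC(=O)[C@@]2(CCC(C)=C(Br)C2)C(C)(C)C1
A4 | alternative 2 | (6R)-6-(2-bromoprop-2-enyl)-3-ethoxy-5,5-dimethyl-6-(3-methylbut-3-enyl)cyclohex-2-en-1-one | CCOC1=CC(=O)[C@@](CC(Br)=C)(CCC(C)=C)C(C)(C)C1
A5 | alternative 3 | (E)-1-bromo-2-methyl-4-(6-methylhept-5-en-2-ylidene)cyclohex-1-ene | CC(C)=CCC/C(C)=C1/CC(Br)=C(C)CC1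
A6 | alternative 3 | (4R,6S)-4,10-dibromo-1,5,5,9-tetramethylspiro[5.5]undeca-1,9-diene | CC1=CC[C@@H](Br)C(C)(C)[C@]12CCC(C)=C(Br)C2
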